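Readings and results are simulated with made-up constants, and the scatter is random.

| flask | starting material | partner | product | time |
|---|---|---|---|---|
| dawn | 50.0 mM | 150 mM |  |  |
| dusk | 30.0 mM | 130 mM |  |  |
| winter | 100 mM | 150 mM |  |  |
| autumn | 50.0 mM | 150 mM | 25.0 mM |  |
| noon | 320 mM | 150 mM |  | 3.8 h |

| dawn run: time / h | dawn run: [product] / mM | dusk run: time / h | dusk run: [product] / mM | winter run: time / h | winter run: [product] / mM | autumn run: time / h | autumn run: [product] / mM |
|---|---|---|---|---|---|---|---|
| 0.14 | 1.73 | 0.14 | 0.97 | 0.14 | 3.40 | 0.14 | 27.15 |
| 0.41 | 7.31 | 0.41 | 4.41 | 0.41 | 11.48 | 0.41 | 32.00 |
| 0.79 | 11.38 | 0.79 | 7.36 | 0.79 | 18.42 | 0.79 | 36.54 |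
| 1.3 | 14.76 | 1.3 | 9.94 | 1.3 | 23.31 | 1.3 | 39.67 |
| 1.8 | 16.58 | 1.8 | 11.00 | 1.8 | 25.92 | 1.8 | 41.92 |
| 2.4 | 17.83 | 2.4 | 11.94 | 2.4 | 28.22 | 2.4 | 42.89 |
| 3.1 | 18.83 | 3.1 | 12.44 | 3.1 | 29.25 | 3.1 | 43.67 |
| 3.8 | 19.06 | 3.8 | 12.95 | 3.8 | 29.69 | 3.8 | 44.17 |

(standard deviation of a reading: 0.2 mM)

- order of the initial rate in [starting material], near the charge of the dawn run, the rate being that where two percent of its starting material are product (one fixed amount of product, the same in the runs compared)
- order of the initial rate in [partner], near the charge of the dawn run, the rate being that where two percent of its starting material are product
- product in the noon run at 3.8 h, as a share of the starting material charged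
- which of these the readings show (the second partner is lost in pairs / the second partner is lost by itself / the substrate is lost by itself / the product binds the second partner / the second partner pairs with itself)

- Overall: starting material + partner -> product.
- Constant volume, constant temperature.
- "The second partner" is partner.
- An order is taken over about fifteen percent of the charge, up and down.

1. Start from the slowness. In the dawn run, product rises by 0.230 mM from 3.1 h to 3.8 h, yet 61.9 % of the charge has not become product. Take the last reading as the stopping point, and call the charge of starting material per product made by then the cost, the inverse of the share.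

2. Put in the main step first. With starting material + partner → product and partner in excess, the cost is 1. The dawn run reads 2.62.

3. Add a side loss in fixed proportion to the main step. This raises the cost but keeps it equal across charges. The winter run reads 3.37, which is higher than dawn, so a fixed proportion does not fit.

4. Add the rest: the cost grows with the product made. Between dawn and winter, both charged with 150 mM of partner, it climbs by 0.0701 mM⁻¹. This rise of cost per mM of product made is the cost slope. Running the line back to zero product leaves a base cost of 1.29, which I read as starting material lost by itself. Added product is not what raises the cost: the autumn run makes 19.2 mM on top of its charge of product, against 19.06 mM in dawn.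

5. Now the noon run. Setting cost equal to base plus slope times product gives my share of 18.4 %. Partner is the limiting reagent of that charge, but this share would use 39.3 % of it.

6. The forecast gives orders of 0.67 in starting material and 0.95 in partner, a share of 14.3 %, and the choice "the second partner is lost by itself": “The partner is therefore lost by itself”. Its share is lower than mine.

7. The simulation gives orders of 0.62 and 0.53, a share of 18.0 %, and the choice "the substrate is lost by itself". The forecast's share and order in starting material hold, its order in partner is 1.79 times too high, and its choice is wrong.

    starting material ⇌ intermediate + by-product (1.170 h⁻¹, 622.8 L mol⁻¹ h⁻¹)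
    intermediate + partner → product (30.82 L mol⁻¹ h⁻¹)
    starting material → decomposed substrate (0.6444 h⁻¹)

The noon run has a cost of 5.56, and the line at that product gives 5.31. Part of that cost is the reaction of starting material to decomposed substrate: without it, the share in the noon run is 27.3 % instead of 18.0 %, a cost of 3.66. For the dusk run, charged with less partner, the same cost slope gives a share of 44.8 %, and its last reading shows 43.2 %.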